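(The numbers in the tables are calculated with constants of no real substance, and the scatter is random.)

The constants of these flasks are not given, so you read them from the winter and dusk runs, through one quantity: the working catalyst, the free catalyst charged minus the impurity charged, which the suspect step free catalyst + impurity takes one for one. For theta it is 13.4 mM.

| flask | solid substrate | free catalyst | impurity | remark | time |
|---|---|---|---|---|---|
| winter | 0.13 M | 9.8 mol% | 6.2 mM | run made earlier |  |
| dusk | 1.2 M | 9.8 mol% | 6.2 mM | run made earlier |  |
| zeta | 0.10 M | 9.8 mol% | 6.2 mM |  | 4.0 min |
| theta | 0.20 M | 9.8 mol% | 6.2 mM |  | 4.0 min |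
| alpha | 0.40 M | 9.8 mol% | 6.2 mM |  | 4.0 min |
| beta | 0.80 M | 9.8 mol% | 6.2 mM |  | 4.0 min |

| run | time / min | target / % | solid substrate / % |
|---|---|---|---|
| winter | 0.500 | 3.2 | 0 |
| winter | 1.00 | 6.3 | 0 |
| winter | 1.50 | 9.0 | 0.9 |
| winter | 2.50 | 13.6 | 0 |
| winter | 3.00 | 15.7 | 0 |
| dusk | 0.250 | 2.1 | 89.0 |
| dusk | 0.667 | 5.3 | 83.6 |
| dusk | 1.33 | 12.0 | 76.8 |
| dusk | 2.00 | 17.9 | 71.0 |
| dusk | 3.00 | 26.6 | 61.9 |

(readings scatter by 0.5 percentage points)

- [target] at the end for zeta, theta, alpha, beta, in this order
- how that number moves from the first to the last of them (falls, then rises / falls all the way / rises all the way / hardly changes / rises, then falls)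

- solid, in amounts per volume of the solution: solid substrate
- on the list of suspects stand: starting material + free catalyst -> catalyst intermediate; catalyst intermediate <-> free catalyst + target; solid substrate <-> starting material; free catalyst + impurity -> spent catalyst
- at the start none of the solid substrate is in solution
- "hardly changes" means that all values lie within two and a half points (for a concentration: within two and a half percent of the largest)

Take the rungs from fast to slow, the two fast ones first. Dissolving is one of them: in dusk, charged minus solid minus target reads 0.107 M at 0.250 min and then levels at 0.135 M, which I take as a reading of the saturation level of [starting material], with catalyst intermediate counted in.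

The impurity is the other, and you solve it at both ends. In dusk the working catalyst is 111 mM and target rises at 0.110 M min⁻¹, a turnover frequency of 0.983 min⁻¹. In winter the working catalyst is 6.54 mM, target rises at 0.00611 M min⁻¹ at a mean [starting material] of 0.116 M, and scaling to saturation gives 1.09 min⁻¹. Counting winter's whole catalyst charge instead gives 0.558 min⁻¹, so I subtract the impurity and carry the mean, 1.04 min⁻¹.

Turnover comes last, one cycle at saturation taking 0.962 min by this reading. The working catalyst is 3.60 mM in zeta, 33.0 mM in alpha and 72.2 mM in beta. By my reckoning theta's solid reserve above saturation lasts 4.71 min, alpha's 7.76 min and beta's 8.90 min, each longer than 4.0 min. So my reckoning is turnover frequency times working catalyst times time: 0.0555 M for theta, 0.137 M for alpha and 0.299 M for beta. Zeta, charged below saturation, gets 0.0111 M.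

The forecast gives 0.016 M, 0.055 M, 0.123 M and 0.26 M, rises all the way, on the ground “This fits slow second-order catalyst kill by impurity”. It stands above mine at zeta and below mine at beta.

The flask gives 0.0135 M, 0.0632 M, 0.146 M and 0.288 M, which rises all the way.

starting material + free catalyst → catalyst intermediate (k = 0.170 L mol⁻¹ s⁻¹); catalyst intermediate ⇌ free catalyst + target (K = 1.10 M, k = 0.510 s⁻¹); solid substrate ⇌ starting material, rate k3*(cs3 - [starting material]) while solid is left; crystals form when [starting material] > cs3 (solubility = 0.130 M, k = 0.190 s⁻¹); free catalyst + impurity → spent catalyst (k = 19.0 L mol⁻¹ s⁻¹) At 4.00 min zeta holds 63.3% of its catalyst as spent catalyst, 35.3% as free catalyst and 1.45% as catalyst intermediate. Theta's working catalyst is 68.4% of its charge, and its free catalyst and catalyst intermediate stand at 62.2% and 6.21%. On beta the working catalyst is 92.1% of the charge, and the flask holds 70.8% free catalyst and 21.3% catalyst intermediate.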